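**Strategy.** The carbocycle (C1, C5–C10) is traced back to a six-membered ring by excising C5: C1 and C6–C10, with the C14 methyl on C10 and the C11–C13 branch on C7, are the carbon frame of (R)-carvone, whose stereocentre becomes C7. In the forward direction a single Lewis-acid-promoted diazoalkane homologation inserts C5 between the carbonyl carbon C1 and the C6 methylene, forming C1–C5 and C5–C6 and the cycloheptanone in one operation. Its precursor is cis-(2S,5R)-dihydrocarvone, a 2-methyl-5-isopropenylcyclohexanone. The new methylenes C5 and C6 flank the ketone and later receive the two ring oxygens.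

Key step: step 3

Remark on numbering: ring carbons are C1, C5, C6, C7, C8, C9, C10; C2–C4 and C15 form the chain on C1; C11–C13 the lactone branch on C7; C14 is the methyl on C10. "α" is the ring face that carries the C14 methyl in the target, "β" the opposite face.

Remark on the chemistry: hydride reduction of (R)-carvone gives mainly the trans (2R,5R) ketone, not the cis (2S,5R) epimer the target needs at C10. The cis epimer is therefore made in step 2 and carried through the key step; any residual C10 epimer is assumed to be removable by chromatography at enone 9.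

**Step 1**
Reactants: 1 (R)-carvone
Product: 2 (2R,5R)-2-methyl-5-(prop-1-en-2-yl)cyclohexan-1-one (trans-dihydrocarvone)
Conditions: LiBH(sec-Bu)3, THF, −78 °C; then H2O
Reagents that add atoms: none
Why: Conjugate hydride reduction of the enone by the hindered borohydride gives the enolate, whose protonation should place the C10 methyl mainly trans to the isopropenyl group, while C7 and the isopropenyl alkene are untouched.

**Step 2**
Reactants: 2 trans-dihydrocarvone
Product: 4 (2S,5R)-2-methyl-5-(prop-1-en-2-yl)cyclohexan-1-one (cis-dihydrocarvone), via pyrrolidine enamine 3 (not isolated)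
Conditions: pyrrolidine, toluene, reflux (Dean–Stark); then AcOH/NaOAc, H2O, 0 °C
Reagents that add atoms: none
Why: Contra-thermodynamic epimerisation through the enamine: in the less substituted enamine allylic 1,3-strain forces the C10 methyl pseudo-axial, which with a pseudo-equatorial isopropenyl group is the cis arrangement; both epimers of 2 equilibrate through the iminium ion, and cold buffered hydrolysis protonates C6, not C10, so the cis ketone should be released.

**Step 3**
Reactants: 4 cis-dihydrocarvone; 5 trimethylsilyldiazomethane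
Product: 7 (2S,5R)-2-methyl-5-(prop-1-en-2-yl)cycloheptan-1-one, via α-silyl ketone 6 (not isolated)
Conditions: AlMe3, CH2Cl2, −78 → −20 °C; then 1 M HCl, THF, 0 °C
Reagents that add atoms: none
Why: AlMe3 binds the C1 carbonyl, the diazo carbon adds to C1, and in the resulting aluminoxy diazonium species the C1–C6 bond anti-periplanar to the leaving N2 migrates to the diazo carbon, which becomes C5 (C1–C5 and C5–C6 formed, C1–C6 broken); the acidic work-up protodesilylates α-silyl ketone 6. This is the Lewis-acid-promoted one-carbon homologation of cyclohexanones with trimethylsilyldiazomethane, a Tiffeneau–Demjanov-type ring expansion. The seven-membered ring is not closed by a cyclisation but arises from the 1,2-alkyl shift that enlarges the existing six-membered ring. No stereocentre is created, since C5 ends as a methylene, and C7 and C10 are spectators. The step needs migration of the C6 methylene and not the C10 methine, which the lower substitution of C6 and the bulk of the silyl and aluminium groups in the adduct favour. It also needs a single insertion, which the hindered α-silyl ketone secures, and retention of the cis C10 configuration, for which the low temperature, the non-basic medium and the cold acidic desilylation are chosen.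

**Step 4**
Reactants: 7 cycloheptanone
Product: 9 (4R,7S)-7-methyl-4-(prop-1-en-2-yl)cyclohept-2-en-1-one, via trimethylsilyl enol ether 8 (not isolated)
Conditions: LiN(i-Pr)2, THF, −78 °C; Me3SiCl; then Pd(OAc)2 (10 mol %), O2, DMSO, rt
Reagents that add atoms: none
Why: Kinetic deprotonation at the less substituted α-carbon C5 and O-silylation give the C1–C5 enol ether, and Saegusa oxidation (divalent palladium enolate, β-hydride loss from C6) installs the C5=C6 enone without enolising C10 or creating a stereocentre.

**Step 5**
Reactants: 9 enone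
Product: 10 (4R,7S)-4-(3-chloroprop-1-en-2-yl)-7-methylcyclohept-2-en-1-one
Conditions: Ca(OCl)2, CO2 (solid), CH2Cl2–H2O, 0 °C
Reagents that add atoms: calcium hypochlorite, [Ca+2].[O-]Cl.[O-]Cl
Why: Ene-type allylic chlorination of the electron-rich 1,1-disubstituted alkene by HOCl (chlorine onto the former terminal methylene, now C12; proton loss from the former methyl, now the C13 methylene), as established for isopropenyl groups next to enones; the conjugated ring alkene is too electron-poor to compete.

**Step 6**
Reactants: 11 (R)-but-3-yn-2-ol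
Product: 12 (R)-(but-3-yn-2-yloxy)(tert-butyl)dimethylsilane
Conditions: t-BuMe2SiCl, imidazole, CH2Cl2, 0 °C → rt
Reagents that add atoms: tert-butyldimethylsilyl chloride, CC(C)(C)[Si](C)(C)Cl
Why: Standard silylation of the secondary alcohol, which protects the future C4 hydroxyl without touching its (R) stereocentre.

**Step 7**
Reactants: 10 chloro enone; 12 silyl-protected alkyne
Product: 15 1α-(trimethylsilyloxy)-1β-[(3R)-3-(tert-butyldimethylsilyloxy)but-1-yn-1-yl]-7α-(3-chloroprop-1-en-2-yl)-10α-methylcyclohept-5-ene, via lithium acetylide 13 (not isolated), via lithium alkoxide 14 (not isolated)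
Conditions: 12, n-BuLi, THF, −78 °C; 10, −78 °C; then Me3SiCl, −78 → 0 °C
Reagents that add atoms: chlorotrimethylsilane, C[Si](C)(C)Cl
Why: 1,2-Addition of the lithium acetylide to the enone carbonyl should occur on the β face, opposite the C10 methyl (pseudo-axial in the favoured half-chair of the cis enone) and the C7 side chain, which sets C1 with its oxygen α; the alkoxide is trapped as the trimethylsilyl ether, and the allylic chloride is inert at this temperature.

**Step 8**
Reactants: 15 allylic chloride
Product: 16 2-substituted acrolein (the 7α-(3-oxoprop-1-en-2-yl) analogue of 15)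
Conditions: N-methylmorpholine N-oxide, NaI (cat.), 4 Å molecular sieves, MeCN, rt → 40 °C
Reagents that add atoms: N-methylmorpholine N-oxide, C[N+]1([O-])CCOCC1
Why: Kornblum-type oxidation: iodide-assisted SN2 displacement of the primary allylic chloride by the N-oxide oxygen and base-induced N–O cleavage give the enal under neutral conditions that spare both silyl ethers, the alkyne and the ring alkene.

**Step 9**
Reactants: 16 enal
Product: 17 acrylic acid (the 7α-(1-carboxyethenyl) analogue of 15)
Conditions: NaClO2, NaH2PO4, 2-methyl-2-butene, t-BuOH–H2O, 0 °C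
Reagents that add atoms: sodium chlorite, [Na+].[O-]Cl=O
Why: Pinnick oxidation of the conjugated aldehyde to the acid; the alkene scavenger removes HOCl before it can reach the ring alkene or the alkyne, and the hindered tertiary trimethylsilyl ether should tolerate the buffered medium.

**Step 10**
Reactants: 17 acrylic acid
Product: 20 cis-fused α-methylene-γ-lactone (12,6α-olide) with 5β-OH; 1α-OH; 1β-alkynyl, via epoxy acid 18 (not isolated), via silylated hydroxy lactone 19 (not isolated)
Conditions: mCPBA, CH2Cl2, 0 °C; then pyridinium p-toluenesulfonate, MeOH, rt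
Reagents that add atoms: meta-chloroperbenzoic acid, OOC(=O)c1cccc(Cl)c1
Why: Peracid epoxidation of the only electron-rich alkene should occur on the β face, anti to both allylic α substituents (the C1 silyl ether and the C7 side chain); 5-exo opening of the epoxide at C6 by the carboxylic acid with inversion then gives the α C6–O bond of the cis-fused lactone and leaves the β C5 hydroxyl, and methanolysis frees the C1 hydroxyl.

**Step 11**
Reactants: 20 diol lactone
Product: 22 α-hydroxy ketone (1α-OH; C2 ketone; 4-O-silyl; 5β-OH; α-methylene lactone), via alkylidene cyclic carbonate 21 (not isolated)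
Conditions: AgOAc (10 mol %), DBU, CO2 (1 MPa), MeCN, rt; then H2O, 40 °C
Reagents that add atoms: carbon dioxide, O=C=O; water, O
Why: Carboxylative cyclisation of the tertiary propargylic alcohol: the C1 carbonate adds 5-exo-dig to the silver-activated alkyne, so oxygen is delivered to C2 only, and hydrolysis of the alkylidene carbonate (and of any carbonate passed on to the C5 hydroxyl) releases CO2 and the ketone without touching a stereocentre.

**Step 12**
Reactants: 22 α-methylene lactone
Product: 23 11,13-dihydro lactone (C13 methyl syn to the carbocycle; H11 cis to H6 and H7)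
Conditions: H2 (1 atm), RhCl(PPh3)3 (cat.), toluene–EtOH, rt
Reagents that add atoms: none
Why: Homogeneous hydrogenation of the exocyclic conjugated methylene delivers hydrogen to the convex face of the cis-fused lactone (the face of H6 and H7), which sets C11, while the ketone is inert and the soluble rhodium catalyst avoids migration of the double bond into the ring.

**Step 13**
Reactants: 23 dihydro lactone; 24 angelic acid
Product: 26 5β-angelate (4-O-tert-butyldimethylsilyl ether of the target), via mixed anhydride 25 (not isolated)
Conditions: 24, 2,4,6-trichlorobenzoyl chloride, Et3N, toluene, rt; then 23, 80 °C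
Reagents that add atoms: none
Why: Yamaguchi-type esterification through the mixed anhydride without a nucleophilic catalyst, conditions under which the (Z)-enoate should not isomerise to the (E)-isomer; only the secondary C5 hydroxyl reacts because the C1 hydroxyl is tertiary, and C5 keeps its configuration.

**Step 14**
Reactants: 26 silyl ether
Product: 27 target CNP0321985.1
Conditions: HF·pyridine, pyridine, THF, 0 °C → rt
Reagents that add atoms: none
Why: Fluoride cleavage of the secondary silyl ether under mildly acidic conditions avoids β-elimination or retro-aldol cleavage of the β-hydroxy ketone and leaves the angelate, the lactone and the tertiary α-ketol intact.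

**Compound list**
1 | (R)-carvone | CC1=CC[C@H](CC1=O)C(C)=C | starting material
2 | (2R,5R)-2-methyl-5-(prop-1-en-2-yl)cyclohexan-1-one (trans-dihydrocarvone) | O=C1C[C@H](C(C)=C)CC[C@H]1C | intermediate
3 | 1-[(3R,6S)-6-methyl-3-(prop-1-en-2-yl)cyclohex-1-en-1-yl]pyrrolidine | C1(N2CCCC2)=C[C@H](C(C)=C)CC[C@@H]1C | intermediate
4 | (2S,5R)-2-methyl-5-(prop-1-en-2-yl)cyclohexan-1-one (cis-dihydrocarvone) | O=C1C[C@H](C(C)=C)CC[C@@H]1C | intermediate
5 | trimethylsilyldiazomethane | C[Si](C)(C)C=[N+]=[N-] | starting material
6 | (2S,5R)-2-methyl-5-(prop-1-en-2-yl)-7-(trimethylsilyl)cycloheptan-1-one (silyl-bearing carbon is C5 of the target; both epimers) | O=C1C([Si](C)(C)C)C[C@H](C(C)=C)CC[C@@H]1C | intermediate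
7 | (2S,5R)-2-methyl-5-(prop-1-en-2-yl)cycloheptan-1-one | O=C1CC[C@H](C(C)=C)CC[C@@H]1C | intermediate
8 | trimethyl{[(4R,7S)-7-methyl-4-(prop-1-en-2-yl)cyclohept-1-en-1-yl]oxy}silane | C[Si](C)(C)OC1=CC[C@H](C(C)=C)CC[C@@H]1C | intermediate
9 | (4R,7S)-7-methyl-4-(prop-1-en-2-yl)cyclohept-2-en-1-one | O=C1C=C[C@H](C(C)=C)CC[C@@H]1C | intermediate
10 | (4R,7S)-4-(3-chloroprop-1-en-2-yl)-7-methylcyclohept-2-en-1-one | O=C1C=C[C@H](C(CCl)=C)CC[C@@H]1C | intermediate
11 | (R)-but-3-yn-2-ol | C#C[C@@H](C)O | starting material
12 | (R)-(but-3-yn-2-yloxy)(tert-butyl)dimethylsilane | C#C[C@@H](C)O[Si](C)(C)C(C)(C)C | intermediate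
13 | lithium acetylide of 12 | [Li]C#C[C@@H](C)O[Si](C)(C)C(C)(C)C | intermediate
14 | lithium alkoxide of the 1,2-adduct (C1–OLi α; alkynyl β) | C1=C[C@H](C(CCl)=C)CC[C@H](C)[C@@]1(O[Li])C#C[C@@H](C)O[Si](C)(C)C(C)(C)C | intermediate
15 | 1α-(trimethylsilyloxy)-1β-[(3R)-3-(tert-butyldimethylsilyloxy)but-1-yn-1-yl]-7α-(3-chloroprop-1-en-2-yl)-10α-methylcyclohept-5-ene | C1=C[C@H](C(CCl)=C)CC[C@H](C)[C@@]1(O[Si](C)(C)C)C#C[C@@H](C)O[Si](C)(C)C(C)(C)C | intermediate
16 | 7α-(3-oxoprop-1-en-2-yl) analogue of 15 (2-substituted acrolein) | C1=C[C@H](C(C=O)=C)CC[C@H](C)[C@@]1(O[Si](C)(C)C)C#C[C@@H](C)O[Si](C)(C)C(C)(C)C | intermediate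
17 | 7α-(1-carboxyethenyl) analogue of 15 (2-substituted acrylic acid) | C1=C[C@H](C(C(=O)O)=C)CC[C@H](C)[C@@]1(O[Si](C)(C)C)C#C[C@@H](C)O[Si](C)(C)C(C)(C)C | intermediate
18 | 5β,6β-epoxide of 17 | O1[C@H]2[C@@H]1[C@H](C(C(=O)O)=C)CC[C@H](C)[C@@]2(O[Si](C)(C)C)C#C[C@@H](C)O[Si](C)(C)C(C)(C)C | intermediate
19 | 1-O-trimethylsilyl ether of 20 | O[C@H]1[C@@H]2OC(=O)C(=C)[C@@H]2CC[C@H](C)[C@@]1(O[Si](C)(C)C)C#C[C@@H](C)O[Si](C)(C)C(C)(C)C | intermediate
20 | cis-fused α-methylene-γ-lactone (C12–O on C6α, C11 on C7α) with 5β-OH, 1α-OH, 1β-[(3R)-3-(tert-butyldimethylsilyloxy)but-1-yn-1-yl] and 10α-methyl | O[C@H]1[C@@H]2OC(=O)C(=C)[C@@H]2CC[C@H](C)[C@@]1(O)C#C[C@@H](C)O[Si](C)(C)C(C)(C)C | intermediate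
21 | spiro (Z)-alkylidene cyclic carbonate of 20 (C1–O–CO–O–C2, C2=C3) | O[C@H]1[C@@H]2OC(=O)C(=C)[C@@H]2CC[C@H](C)[C@]13OC(=O)O/C3=C\[C@@H](C)O[Si](C)(C)C(C)(C)C | intermediate
22 | α-hydroxy ketone: 1α,5β-dihydroxy, C2 ketone, (4R)-4-(tert-butyldimethylsilyloxy), α-methylene 12,6α-lactone | O[C@H]1[C@@H]2OC(=O)C(=C)[C@@H]2CC[C@H](C)[C@@]1(O)C(=O)C[C@@H](C)O[Si](C)(C)C(C)(C)C | intermediate
23 | 11,13-dihydro derivative of 22 (C13 methyl syn to the carbocycle) | O[C@H]1[C@@H]2OC(=O)[C@H](C)[C@@H]2CC[C@H](C)[C@@]1(O)C(=O)C[C@@H](C)O[Si](C)(C)C(C)(C)C | intermediate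
24 | angelic acid, (Z)-2-methylbut-2-enoic acid | C/C=C(/C)C(=O)O | starting material
25 | angelic 2,4,6-trichlorobenzoic anhydride | C/C=C(/C)C(=O)OC(=O)c1c(Cl)cc(Cl)cc1Cl | intermediate
26 | 5β-angelate of 23 (4-O-tert-butyldimethylsilyl ether of the target) | C/C=C(/C)C(=O)O[C@H]1[C@@H]2OC(=O)[C@H](C)[C@@H]2CC[C@H](C)[C@@]1(O)C(=O)C[C@@H](C)O[Si](C)(C)C(C)(C)C | intermediate
27 | CNP0321985.1 | C/C=C(/C)C(=O)O[C@H]1[C@@H]2OC(=O)[C@H](C)[C@@H]2CC[C@H](C)[C@@]1(O)C(=O)C[C@@H](C)O | target

**Step count and risks**
Total: 14 steps. Longest linear sequence: 13 steps (steps 1–5 and 7–14, from (R)-carvone).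

Steps most likely to fail:

- **Step 3.** Competing migration of the C10 methine, a second insertion, or loss of the cis C10 configuration under the Lewis acid would erode the key step. The fallback keeps the same bond changes but uses a diazoacetate and a separate decarboxylation. It sets out from 4, which with allyl diazoacetate and BF3·OEt2 in CH2Cl2 should give allyl (3S,6R)-3-methyl-2-oxo-6-(prop-1-en-2-yl)cycloheptane-1-carboxylate F1, the ester sitting on the inserted carbon C5. Deallylation and decarboxylation with Pd(PPh3)4 (zerovalent palladium) and morpholine in THF at room temperature then return to 7.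

- **Step 7.** The acetylide may attack the α face, syn to the C10 methyl, if the conformer with an equatorial methyl reacts faster, giving the C1 epimer.

- **Step 11.** Carboxylation of the hindered tertiary alkoxide may be slow, the amidine base may add to or isomerise the methylene lactone, and the C5 hydroxyl may cyclise onto the alkyne. The fallback replaces the carbonate tether from O1 by a silicon tether from O5. It sets out from 20, which with ClSiHMe2 and Et3N should give the bis(dimethylsilyl) ether F2. H2PtCl6-catalysed intramolecular 5-exo-dig hydrosilylation from the C5 silyl ether places silicon on C2 in the cyclic alkenyl siloxane F3. Tamao–Fleming oxidation (H2O2, KF, KHCO3, THF–MeOH) converts the C2–Si bond into the ketone and frees both hydroxyls, coming back at 22.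

Further compounds
F1 | step 3 | allyl (3S,6R)-3-methyl-2-oxo-6-(prop-1-en-2-yl)cycloheptane-1-carboxylate (C1 epimers) | O=C1C(C(=O)OCC=C)C[C@H](C(C)=C)CC[C@@H]1C
F2 | step 11 | 1α,5β-bis(dimethylsilyl) ether of 20 | C[SiH](C)O[C@H]1[C@@H]2OC(=O)C(=C)[C@@H]2CC[C@H](C)[C@@]1(O[SiH](C)C)C#C[C@@H](C)O[Si](C)(C)C(C)(C)C
F3 | step 11 | cyclic alkenyl siloxane (O5–SiMe2–C2, exocyclic C2=C3, 1α-O-dimethylsilyl) | C[Si]1(C)O[C@H]2[C@@H]3OC(=O)C(=C)[C@@H]3CC[C@H](C)[C@@]2(O[SiH](C)C)/C1=C\[C@@H](C)O[Si](C)(C)C(C)(C)C
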